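**Assumption:** commercial (R)-but-3-yn-2-ol (≥98% ee) is taken as the only source of chirality; the target is (2R,3R,4S), i.e. 2,3-trans / 3,4-cis on the chroman. The route is designed on paper and has not been run.

## Retrosynthetic overview

1. Sideroxylonal A ⇒ fourfold C-formylation of the bis-phloroglucinol chroman 14 (all four free aryl C–H positions, so no regiochemical issue).
2. 14 ⇒ lactol 12 + phloroglucinol: the C2–aryl bond and the C2 configuration come from Friedel–Crafts arylation of the cyclic oxocarbenium ion, trans to the C3 isopropyl.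
3. 12 ⇒ cis-dihydrocoumarin 11 ⇒ syn acid 7 (propenyl → isobutyl by cross-metathesis and hydrogenation; demethylative lactonisation).
4. 7 ⇒ Ireland–Claisen [3,3] rearrangement of allylic isovalerate 6: this forms the C3–C4 bond and sets both C3 and C4 by 1,3-chirality transfer from the carbinol of (R)-but-3-yn-2-ol.
5. Ring order: both aromatic rings are bought; the only ring made is the pyran, closed as the lactone (step 7) after the [3,3] step and re-functionalised at C2 in steps 8–9.

## Route

**Step 1**
Reactants: 1, 2-iodo-1,3,5-trimethoxybenzene; 2, (R)-but-3-yn-2-ol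
Product: 3, (2R)-4-(2,4,6-trimethoxyphenyl)but-3-yn-2-ol
Conditions: Pd(PPh3)2Cl2 (3 mol%), CuI (5 mol%), Et3N/THF, 60 °C
Reagents that add atoms: none beyond reactants 1 and 2
Why: Sonogashira coupling joins the aryl iodide to the terminal alkyne; the carbinol stereocentre is not involved.

**Step 2**
Reactants: 3
Product: 4, (2R,3E)-4-(2,4,6-trimethoxyphenyl)but-3-en-2-ol
Conditions: Red-Al, THF, 0 °C → rt; Rochelle-salt work-up (no acid)
Reagents that add atoms: none
Why: Hydroxyl-directed trans-hydroalumination of the propargylic alcohol gives only the (E)-allylic alcohol, with the stereocentre untouched.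

**Step 3**
Reactants: 4; 5, 3-methylbutanoyl (isovaleryl) chloride
Product: 6, (2R,3E)-4-(2,4,6-trimethoxyphenyl)but-3-en-2-yl 3-methylbutanoate
Conditions: pyridine, DMAP (cat.), CH2Cl2, 0 °C → rt; purify on Et3N-deactivated silica
Reagents that add atoms: isovaleryl chloride, CC(C)CC(=O)Cl
Why: Simple O-acylation under basic conditions, which avoids ionising the electron-rich cinnamyl-type ester.

**Step 4 (key step)**
Reactants: 6
Product: 7, (2R,3S,4E)-2-(propan-2-yl)-3-(2,4,6-trimethoxyphenyl)hex-4-enoic acid
Conditions: LDA, THF/DMPU (4:1), −78 °C; TBSCl, −78 → 50 °C; then 1 M HCl/THF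
Reagents that add atoms: none
Why: Ireland–Claisen [3,3]-sigmatropic rearrangement: the (Z)-silyl ketene acetal (DMPU conditions) and the (E)-alkene react through a chair transition state with Me, i-Pr and aryl pseudo-equatorial, so suprafacial transfer from the (R) C–O centre sets the aryl-bearing carbon as S and the syn relationship sets the isopropyl-bearing carbon as R.

**Step 5**
Reactants: 7; 8, 2-methylbut-2-ene
Product: 9, (2R,3S)-5-methyl-2-(propan-2-yl)-3-(2,4,6-trimethoxyphenyl)hex-4-enoic acid
Conditions: Hoveyda–Grubbs II (10 mol%), 1,4-benzoquinone (10 mol%), 2-methylbut-2-ene/CH2Cl2, 40 °C, sealed tube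
Reagents that add atoms: 2-methylbut-2-ene, CC=C(C)C (supplies the =C(CH3)2 unit)
Why: Olefin cross-metathesis exchanges the propenyl terminus for isopropylidene; benzoquinone suppresses Ru–H alkene migration that would endanger the benzylic stereocentre.

**Step 6**
Reactants: 9
Product: 10, (2R,3S)-5-methyl-2-(propan-2-yl)-3-(2,4,6-trimethoxyphenyl)hexanoic acid
Conditions: H2 (1 atm), PtO2, EtOAc, rt
Reagents that add atoms: none
Why: Catalytic hydrogenation of the trisubstituted alkene completes the isobutyl group; Pt is chosen over Pd to minimise double-bond isomerisation, and no stereocentre is touched.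

**Step 7**
Reactants: 10
Product: 11, (3R,4S)-5,7-dihydroxy-4-(2-methylpropyl)-3-(propan-2-yl)-3,4-dihydro-2H-chromen-2-one
Conditions: BBr3 (5 equiv), CH2Cl2, −78 °C → rt; aqueous work-up, then TsOH (cat.), PhMe, 50 °C
Reagents that add atoms: none
Why: Lewis-acid cleavage of the three aryl methyl ethers, then spontaneous lactonisation of the ortho-phenol onto the acid, closes the pyran ring with the 3,4-cis relationship retained.

**Step 8**
Reactants: 11
Product: 12, (3R,4S)-4-(2-methylpropyl)-3-(propan-2-yl)-3,4-dihydro-2H-chromene-2,5,7-triol (lactol, anomeric mixture, used crude)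
Conditions: DIBAL-H (4 equiv), CH2Cl2/THF, −78 °C; Rochelle-salt work-up
Reagents that add atoms: none
Why: Partial reduction of the aryl lactone to the 2-chromanol at low temperature (two equivalents are consumed by the phenols); C3 is not epimerised at −78 °C.

**Step 9**
Reactants: 12; 13, phloroglucinol
Product: 14, (2R,3R,4S)-4-(2-methylpropyl)-3-(propan-2-yl)-2-(2,4,6-trihydroxyphenyl)-3,4-dihydro-2H-chromene-5,7-diol
Conditions: phloroglucinol (10 equiv), TsOH·H2O (10 mol%), dioxane/MeCN, 0 °C → rt
Reagents that add atoms: phloroglucinol, Oc1cc(O)cc(O)c1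
Why: Friedel–Crafts C-arylation of the lactol-derived oxocarbenium ion; attack occurs anti to the pseudo-axial C4 isobutyl and trans to the C3 isopropyl, and the acid-labile benzylic C2–O bond lets any cis isomer equilibrate to the 2,3-trans (2R) chroman. The large excess of phloroglucinol outcompetes self-condensation through ring A.

**Step 10**
Reactants: 14
Product: 15, sideroxylonal A
Conditions: POCl3/DMF (excess), MeCN, 0 °C → rt; then H2O, 50 °C
Reagents that add atoms: N,N-dimethylformamide, CN(C)C=O (formyl carbons); water, O (formyl oxygens on iminium hydrolysis)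
Why: Exhaustive Vilsmeier–Haack formylation of both phloroglucinol-type rings at their only free positions (C6, C8, C3′, C5′), as in the diformylation of phloroglucinol itself; no stereocentre is involved.

## Compound list

1 | 2-iodo-1,3,5-trimethoxybenzene | COc1cc(OC)c(I)c(OC)c1 | starting material
2 | (R)-but-3-yn-2-ol | C[C@@H](O)C#C | starting material (chiral)
3 | (2R)-4-(2,4,6-trimethoxyphenyl)but-3-yn-2-ol | C[C@@H](O)C#Cc1c(OC)cc(OC)cc1OC | intermediate
4 | (2R,3E)-4-(2,4,6-trimethoxyphenyl)but-3-en-2-ol | C[C@@H](O)/C=C/c1c(OC)cc(OC)cc1OC | intermediate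
5 | 3-methylbutanoyl chloride | CC(C)CC(=O)Cl | starting material
6 | (2R,3E)-4-(2,4,6-trimethoxyphenyl)but-3-en-2-yl 3-methylbutanoate | C[C@@H](OC(=O)CC(C)C)/C=C/c1c(OC)cc(OC)cc1OC | intermediate
7 | (2R,3S,4E)-2-(propan-2-yl)-3-(2,4,6-trimethoxyphenyl)hex-4-enoic acid | C/C=C/[C@H](c1c(OC)cc(OC)cc1OC)[C@@H](C(C)C)C(=O)O | intermediate
8 | 2-methylbut-2-ene | CC=C(C)C | starting material
9 | (2R,3S)-5-methyl-2-(propan-2-yl)-3-(2,4,6-trimethoxyphenyl)hex-4-enoic acid | CC(C)=C[C@H](c1c(OC)cc(OC)cc1OC)[C@@H](C(C)C)C(=O)O | intermediate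
10 | (2R,3S)-5-methyl-2-(propan-2-yl)-3-(2,4,6-trimethoxyphenyl)hexanoic acid | CC(C)C[C@H](c1c(OC)cc(OC)cc1OC)[C@@H](C(C)C)C(=O)O | intermediate
11 | (3R,4S)-5,7-dihydroxy-4-(2-methylpropyl)-3-(propan-2-yl)-3,4-dihydro-2H-chromen-2-one | CC(C)C[C@@H]1c2c(O)cc(O)cc2OC(=O)[C@@H]1C(C)C | intermediate
12 | (3R,4S)-4-(2-methylpropyl)-3-(propan-2-yl)-3,4-dihydro-2H-chromene-2,5,7-triol (anomeric mixture) | CC(C)C[C@@H]1c2c(O)cc(O)cc2OC(O)[C@@H]1C(C)C | intermediate
13 | phloroglucinol | Oc1cc(O)cc(O)c1 | starting material
14 | (2R,3R,4S)-4-(2-methylpropyl)-3-(propan-2-yl)-2-(2,4,6-trihydroxyphenyl)-3,4-dihydro-2H-chromene-5,7-diol | CC(C)C[C@@H]1c2c(O)cc(O)cc2O[C@@H](c2c(O)cc(O)cc2O)[C@@H]1C(C)C | intermediate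
15 | sideroxylonal A | CC(C)C[C@@H]1c2c(O)c(C=O)c(O)c(C=O)c2O[C@@H](c2c(O)c(C=O)c(O)c(C=O)c2O)[C@@H]1C(C)C | target

## Summary

Total steps: 10. Longest linear sequence: 10 (from 1 or 2).

**Steps most likely to fail, with fallbacks**

- **Step 5 (cross-metathesis).** The internal alkene sits next to a congested benzylic CH, so turnover may be slow and isomerisation may compete. Fallback: drop metathesis and cleave the propenyl group of 7 (as its methyl ester) with OsO4/NaIO4 to the aldehyde, olefinate with salt-free Ph3P=C(CH3)2 at low temperature, then hydrogenate to the same isobutyl compound.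
- **Step 10 (late tetraformylation).** The acid-labile C2–O and C2–aryl bonds of 14 may not survive, and formylation may stop short of four. Fallback: bring the formyl groups in differently. Stop step 7 at mono-demethylative lactonisation (5,7-di-O-methyl lactone), reduce to the lactol, condense it with 2,4-diformylphloroglucinol (Knoevenagel, then o-quinone-methide oxa-Michael ring closure), then formylate ring A alone by Rieche reaction (Cl2CHOMe/TiCl4) and demethylate with BCl3.
- **Step 4 (Ireland–Claisen).** Bond formation occurs at a carbon bearing a di-ortho-substituted aryl, the electron-rich ester can ionise, and the Z-enolate ratio limits the dr. Fallback: reverse the roles of the partners. Use the (2,4,6-trimethoxyphenyl)acetate of enantiopure (E)-5-methylhex-3-en-2-ol so the aryl sits on the enolate carbon; the rearranged acid then gives the C2 aldehyde directly by ozonolysis of its propenyl group, and the carboxyl is homologated to isobutyl.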